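**Retrosynthetic overview**
1. Key C–O disconnection: the C9 ester bond. Target 28 comes from macrocyclic 8,9-vinyl carbonate 23 and epoxy acid 27 by a palladium/borane allylic acyloxylation that retains C9 and frees 8-OH in the same step.
2. The ten-membered ring (closed last of the carbon rings) comes from C3–C4 alkenyl–aldehyde (Ni/Cr) cyclisation of iodo-aldehyde 19; the C3 alcohol is then acetylated.
3. The cis-γ-lactone (C6–C7) comes from Z-2-(bromomethyl)enoate 16 and (Z)-3-iodobut-2-enal 4 by chromium-mediated allylation/lactonisation.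
4. Bromide 16 comes from L-tartaric acid bis-amide 7 (C8, C9) by mono-methylation, Z-selective Wittig (1(10)-olefin), amide reduction and Morita–Baylis–Hillman/bromination.
5. Ring order: dioxolane (chiral pool) → γ-lactone → ten-membered ring → cyclic carbonate (opened in the key step). The side-chain epoxide is set by Sharpless epoxidation.

Assumption: 7 (acetonide of commercial N,N,N′,N′-tetramethyl-L-tartramide) and 24 (tiglyl alcohol) are bought as such; locants C1–C15 follow germacrane numbering.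

This is a paper design: no step has been run, and the selectivities stated are expectations from analogy.

**Route**

Step 1
Reactants: 1 but-2-yn-1-ol
Product: 3 (Z)-3-iodobut-2-en-1-ol, via cyclic alkenylalanate 2 (not isolated)
Conditions: NaAlH2(OCH2CH2OMe)2, THF, 0 °C to rt; then I2, −78 to 0 °C
Reagents that add atoms: iodine, II
Why: Hydroxyl-directed trans-hydroalumination puts aluminium on C3 cis to the carbinol carbon in a five-membered alanate, and iodinolysis with retention gives only the Z vinyl iodide (Corey-type hydroalumination–iodination).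

Step 2
Reactants: 3 (Z)-3-iodobut-2-en-1-ol
Product: 4 (Z)-3-iodobut-2-enal
Conditions: MnO2, CH2Cl2, rt, dark
Reagents that add atoms: none
Why: Neutral allylic oxidation with MnO2 leaves the Z geometry and the C–I bond intact.

Step 3
Reactants: 5 3-bromo-1,1-dimethoxypropane
Product: 6 (3,3-dimethoxypropyl)triphenylphosphonium bromide
Conditions: PPh3, MeCN, reflux
Reagents that add atoms: triphenylphosphine, c1ccc(cc1)P(c1ccccc1)c1ccccc1
Why: SN2 quaternisation of the phosphine by a primary bromide (phosphonium salt formation), with the acetal inert.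

Step 4
Reactants: 7 (4R,5R)-N,N,N′,N′,2,2-hexamethyl-1,3-dioxolane-4,5-dicarboxamide
Product: 9 (4R,5R)-5-acetyl-N,N,2,2-tetramethyl-1,3-dioxolane-4-carboxamide, via magnesium hemiaminal adduct 8 (not isolated)
Conditions: MeMgBr (1.5 equiv), THF, −15 to 0 °C; then aq NH4Cl
Reagents that add atoms: methylmagnesium bromide, C[Mg]Br
Why: Grignard addition to a tertiary amide gives a chelated hemiaminal that survives until quench and deactivates the second amide, so the mono-ketone results (tartramide desymmetrisation) with both pool-derived stereocentres untouched.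

Step 5
Reactants: 9 (4R,5R)-5-acetyl-N,N,2,2-tetramethyl-1,3-dioxolane-4-carboxamide; 6 (3,3-dimethoxypropyl)triphenylphosphonium bromide
Product: 11 (4R,5S)-5-[(Z)-5,5-dimethoxypent-2-en-2-yl]-N,N,2,2-tetramethyl-1,3-dioxolane-4-carboxamide, via phosphorus ylide 10 (not isolated)
Conditions: 6, KN(SiMe3)2, THF, 0 °C; then 9, −78 °C to rt
Reagents that add atoms: none
Why: Salt-free Wittig olefination of an α-alkoxy methyl ketone with an unstabilised ylide places the alkoxy-bearing carbon cis to the ylide chain, setting the 1(10)Z trisubstituted olefin.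

Step 6
Reactants: 11 (4R,5S)-5-[(Z)-5,5-dimethoxypent-2-en-2-yl]-N,N,2,2-tetramethyl-1,3-dioxolane-4-carboxamide
Product: 13 (4R,5S)-5-[(Z)-5,5-dimethoxypent-2-en-2-yl]-2,2-dimethyl-1,3-dioxolane-4-carbaldehyde, via zirconium hemiaminal 12 (not isolated)
Conditions: Cp2Zr(H)Cl (1.6 equiv), THF, rt, 20 min; then silica gel
Reagents that add atoms: none
Why: Reduction of the tertiary amide with Cp2Zr(H)Cl stops at the zirconated hemiaminal and releases the aldehyde on work-up (Schwartz amide reduction), while the trisubstituted alkene and both acetals are inert and the trans-dioxolane resists epimerisation.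

Step 7
Reactants: 13 (4R,5S)-5-[(Z)-5,5-dimethoxypent-2-en-2-yl]-2,2-dimethyl-1,3-dioxolane-4-carbaldehyde; 14 methyl acrylate
Product: 15 methyl 2-{[(4S,5S)-5-((Z)-5,5-dimethoxypent-2-en-2-yl)-2,2-dimethyl-1,3-dioxolan-4-yl](hydroxy)methyl}prop-2-enoate (both carbinol epimers)
Conditions: DABCO (1 equiv), MeOH, rt, 3–5 d
Reagents that add atoms: none
Why: Morita–Baylis–Hillman reaction of an activated α-alkoxy aldehyde; the new carbinol centre is left as a mixture because step 8 erases it.

Step 8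
Reactants: 15 Morita–Baylis–Hillman adduct (both carbinol epimers)
Product: 16 methyl (Z)-2-(bromomethyl)-3-[(4S,5S)-5-((Z)-5,5-dimethoxypent-2-en-2-yl)-2,2-dimethyl-1,3-dioxolan-4-yl]prop-2-enoate
Conditions: NBS, Me2S, CH2Cl2, −20 °C; then 15, 0 °C
Reagents that add atoms: N-bromosuccinimide, BrN1C(=O)CCC1=O
Why: Corey–Kim-type activation of the alcohol as an alkoxysulfonium salt and SN2′ attack of bromide give the favoured Z 2-(bromomethyl)enoate under non-acidic conditions that spare both acetals.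

Step 9
Reactants: 16 Z-2-(bromomethyl)enoate; 4 (Z)-3-iodobut-2-enal
Product: 18 (4S,5R)-5-[(Z)-2-iodoprop-1-en-1-yl]-3-methylidene-4-[(4S,5S)-5-((Z)-5,5-dimethoxypent-2-en-2-yl)-2,2-dimethyl-1,3-dioxolan-4-yl]oxolan-2-one (4,5-cis), via open-chain hydroxy ester 17 (not isolated)
Conditions: CrCl2 (3 equiv, nickel-free), THF, 0 °C to rt; then PPTS (cat.), CH2Cl2, rt
Reagents that add atoms: none
Why: Chromium-mediated 2-(alkoxycarbonyl)allylation (Barbier/Nozaki–Hiyama type) through a closed chair transition state: the Z allyl unit gives the syn adduct and hence the cis-lactone, and attack anti to the C8–C9 bond with H-8 eclipsed (A(1,3) strain, alkoxy outside) sets C6 and C7 relative to C8.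

Step 10
Reactants: 18 cis-lactone dimethyl acetal
Product: 19 (Z)-4-{(4S,5S)-5-[(2R,3S)-2-((Z)-2-iodoprop-1-en-1-yl)-4-methylidene-5-oxooxolan-3-yl]-2,2-dimethyl-1,3-dioxolan-4-yl}pent-3-enal
Conditions: LiBF4, MeCN/H2O (98:2), rt
Reagents that add atoms: water, O
Why: Mild Lewis-acid hydrolysis cleaves the acyclic dimethyl acetal far faster than the dioxolane ketal, and the β,γ-unsaturated aldehyde is used at once to avoid conjugation.

Step 11
Reactants: 19 iodo-aldehyde
Product: 20 (1(10)Z,4Z)-3β-hydroxy-8β,9α-(isopropylidenedioxy)germacra-1(10),4,11(13)-trien-12,6β-olide (H-6α, H-7α)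
Conditions: CrCl2 (10 equiv), NiCl2 (0.1 equiv), DMSO/THF (3:1), 0.003 M, slow addition, rt
Reagents that add atoms: none
Why: Nozaki–Hiyama–Kishi alkenyl–aldehyde addition at high dilution closes the ten-membered ring with retention of the Z vinyl geometry, and the C3 carbinol is set under substrate control by the lactone- and acetonide-constrained chain (its sense is not predictable in advance and is corrected by the fallback if wrong).

Step 12
Reactants: 20 macrocyclic allylic alcohol
Product: 21 (1(10)Z,4Z)-3β-acetoxy-8β,9α-(isopropylidenedioxy)germacra-1(10),4,11(13)-trien-12,6β-olide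
Conditions: Ac2O, pyridine, DMAP (cat.), CH2Cl2, 0 °C to rt
Reagents that add atoms: acetic anhydride, CC(=O)OC(C)=O
Why: DMAP-catalysed acylation of the secondary allylic alcohol with retention at C3.

Step 13
Reactants: 21 acetonide acetate
Product: 22 (1(10)Z,4Z)-3β-acetoxy-8β,9α-dihydroxygermacra-1(10),4,11(13)-trien-12,6β-olide
Conditions: AcOH/H2O (4:1), 40 °C
Reagents that add atoms: none
Why: Acid hydrolysis of the trans-fused acetonide under conditions too mild to ionise the allylic acetate or shift the lactone.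

Step 14
Reactants: 22 diol
Product: 23 (1(10)Z,4Z)-3β-acetoxy-8β,9α-(carbonyldioxy)germacra-1(10),4,11(13)-trien-12,6β-olide
Conditions: CDI, DMAP (cat.), CH2Cl2, rt to 40 °C
Reagents that add atoms: 1,1′-carbonyldiimidazole, O=C(n1ccnc1)n1ccnc1
Why: Carbonylation of the 1,2-diol gives the five-membered cyclic carbonate, which makes O-9 an allylic leaving group while masking O-8.

Step 15
Reactants: 24 (E)-2-methylbut-2-en-1-ol
Product: 25 [(2S,3S)-2,3-dimethyloxiran-2-yl]methanol
Conditions: Ti(OiPr)4 (10 mol%), L-(+)-diethyl tartrate (12 mol%), t-BuOOH, 4 Å molecular sieves, CH2Cl2, −20 °C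
Reagents that add atoms: tert-butyl hydroperoxide, CC(C)(C)OO
Why: Sharpless asymmetric epoxidation, in which L-(+)-tartrate delivers oxygen to the face giving the (2S,3S)-epoxy alcohol and the E olefin fixes the cis relation of the two methyl groups.

Step 16
Reactants: 25 [(2S,3S)-2,3-dimethyloxiran-2-yl]methanol
Product: 27 (2R,3S)-2,3-dimethyloxirane-2-carboxylic acid, via epoxy aldehyde 26 (not isolated)
Conditions: RuCl3·xH2O (2 mol%), NaIO4, MeCN/EtOAc/H2O, 0 °C to rt
Reagents that add atoms: water, O; NaIO4 (terminal oxidant), [Na+].[O-]I(=O)(=O)=O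
Why: Ruthenium tetroxide oxidation of the primary alcohol to the acid through the aldehyde hydrate leaves both epoxide centres untouched (C2 becomes R only through the priority change).

Step 17
Reactants: 23 macrocyclic vinyl carbonate; 27 (2R,3S)-2,3-dimethyloxirane-2-carboxylic acid (1.3 equiv)
Product: 28 target, (1(10)Z,4Z)-3β-acetoxy-8β-hydroxy-9α-[(2R,3S)-2,3-dimethyloxirane-2-carbonyloxy]germacra-1(10),4,11(13)-trien-12,6β-olide, (3S,6S,7R,8S,9S)
Conditions: Pd2(dba)3·CHCl3 (2.5 mol%), PPh3 (10 mol%), BEt3 (20 mol%), THF, 0 °C to rt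
Reagents that add atoms: none
Why: Proposed new method: zerovalent palladium ionises only the strained allylic carbonate C9–O bond (anti to O-9 and faster than the acetate or lactone allylic esters), loss of CO2 leaves the 8-alkoxide, which BEt3 and acid 27 turn into an acyloxyborate that returns the carboxylate to the proximal terminus C9 on the face opposite palladium (double inversion, so 9α is retained, and the olefin stays Z if tethered capture outruns isomerisation of the anti,anti allyl), and protonolysis frees 8-OH; the closest known reactions are palladium/borane co-catalysed branched-selective additions of alcohols or water to vinyl epoxides and vinylethylene carbonates (Tsuji–Trost allylic substitution), not yet shown for a carboxylic acid on a ring-embedded trisubstituted vinyl carbonate.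

**Compound list**
1 | but-2-yn-1-ol | CC#CCO | starting material
2 | sodium cyclic Z-alkenylalanate (2,2-bis(2-methoxyethoxy)-3-methyl-2,5-dihydro-1,2-oxaluminol-2-ide) | [Na+].COCCO[Al-]1(OCCOC)OCC=C1C | intermediate
3 | (Z)-3-iodobut-2-en-1-ol | OC/C=C(/C)I | intermediate
4 | (Z)-3-iodobut-2-enal | O=C/C=C(/C)I | intermediate
5 | 3-bromo-1,1-dimethoxypropane | COC(OC)CCBr | starting material
6 | (3,3-dimethoxypropyl)triphenylphosphonium bromide | COC(OC)CC[P+](c1ccccc1)(c1ccccc1)c1ccccc1.[Br-] | intermediate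
7 | (4R,5R)-N,N,N′,N′,2,2-hexamethyl-1,3-dioxolane-4,5-dicarboxamide | CN(C)C(=O)[C@H](OC(C)(C)O1)[C@@H]1C(=O)N(C)C | starting material
8 | bromomagnesium hemiaminal alkoxide from mono-addition to 7 (new carbon undefined, dioxolane 4R,5R) | CC(O[Mg]Br)(N(C)C)[C@H](OC(C)(C)O1)[C@@H]1C(=O)N(C)C | intermediate
9 | (4R,5R)-5-acetyl-N,N,2,2-tetramethyl-1,3-dioxolane-4-carboxamide | CC(=O)[C@H](OC(C)(C)O1)[C@@H]1C(=O)N(C)C | intermediate
10 | (3,3-dimethoxypropylidene)triphenylphosphorane | COC(OC)CC=P(c1ccccc1)(c1ccccc1)c1ccccc1 | intermediate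
11 | (4R,5S)-5-[(Z)-5,5-dimethoxypent-2-en-2-yl]-N,N,2,2-tetramethyl-1,3-dioxolane-4-carboxamide | COC(OC)C/C=C(/C)[C@H](OC(C)(C)O1)[C@@H]1C(=O)N(C)C | intermediate
12 | chlorozirconocene hemiaminal alkoxide of 11 (new carbon undefined) | COC(OC)C/C=C(/C)[C@H](OC(C)(C)O1)[C@@H]1C(O[Zr](Cl)(C2C=CC=C2)C2C=CC=C2)N(C)C | intermediate
13 | (4R,5S)-5-[(Z)-5,5-dimethoxypent-2-en-2-yl]-2,2-dimethyl-1,3-dioxolane-4-carbaldehyde | COC(OC)C/C=C(/C)[C@H](OC(C)(C)O1)[C@@H]1C=O | intermediate
14 | methyl acrylate | C=CC(=O)OC | starting material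
15 | methyl 2-{[(4S,5S)-5-((Z)-5,5-dimethoxypent-2-en-2-yl)-2,2-dimethyl-1,3-dioxolan-4-yl](hydroxy)methyl}prop-2-enoate, both carbinol epimers | COC(OC)C/C=C(/C)[C@H](OC(C)(C)O1)[C@@H]1C(O)C(=C)C(=O)OC | intermediate
16 | methyl (Z)-2-(bromomethyl)-3-[(4S,5S)-5-((Z)-5,5-dimethoxypent-2-en-2-yl)-2,2-dimethyl-1,3-dioxolan-4-yl]prop-2-enoate | COC(OC)C/C=C(/C)[C@H](OC(C)(C)O1)[C@@H]1/C=C(\CBr)C(=O)OC | intermediate
17 | methyl (Z)-4-hydroxy-6-iodo-2-methylidene-3-[(4S,5S)-5-((Z)-5,5-dimethoxypent-2-en-2-yl)-2,2-dimethyl-1,3-dioxolan-4-yl]hept-5-enoate, syn adduct with C6/C7 as in 18 (formed as its chromium alkoxide) | COC(=O)C(=C)[C@@H]([C@@H](O)/C=C(/C)I)[C@@H]1OC(C)(C)O[C@H]1/C(C)=C\CC(OC)OC | intermediate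
18 | (4S,5R)-5-[(Z)-2-iodoprop-1-en-1-yl]-3-methylidene-4-[(4S,5S)-5-((Z)-5,5-dimethoxypent-2-en-2-yl)-2,2-dimethyl-1,3-dioxolan-4-yl]oxolan-2-one (cis-lactone) | C=C1C(=O)O[C@@H](/C=C(/C)I)[C@H]1[C@@H]2OC(C)(C)O[C@H]2/C(C)=C\CC(OC)OC | intermediate
19 | (Z)-4-{(4S,5S)-5-[(2R,3S)-2-((Z)-2-iodoprop-1-en-1-yl)-4-methylidene-5-oxooxolan-3-yl]-2,2-dimethyl-1,3-dioxolan-4-yl}pent-3-enal | C=C1C(=O)O[C@@H](/C=C(/C)I)[C@H]1[C@@H]2OC(C)(C)O[C@H]2/C(C)=C\CC=O | intermediate
20 | (1(10)Z,4Z)-3β-hydroxy-8β,9α-(isopropylidenedioxy)germacra-1(10),4,11(13)-trien-12,6β-olide | C=C1C(=O)O[C@H]2/C=C(/C)[C@@H](O)C/C=C(/C)[C@H](OC(C)(C)O3)[C@@H]3[C@@H]12 | intermediate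
21 | (1(10)Z,4Z)-3β-acetoxy-8β,9α-(isopropylidenedioxy)germacra-1(10),4,11(13)-trien-12,6β-olide | C=C1C(=O)O[C@H]2/C=C(/C)[C@@H](OC(C)=O)C/C=C(/C)[C@H](OC(C)(C)O3)[C@@H]3[C@@H]12 | intermediate
22 | (1(10)Z,4Z)-3β-acetoxy-8β,9α-dihydroxygermacra-1(10),4,11(13)-trien-12,6β-olide | C=C1C(=O)O[C@H]2/C=C(/C)[C@@H](OC(C)=O)C/C=C(/C)[C@H](O)[C@@H](O)[C@@H]12 | intermediate
23 | (1(10)Z,4Z)-3β-acetoxy-8β,9α-(carbonyldioxy)germacra-1(10),4,11(13)-trien-12,6β-olide | C=C1C(=O)O[C@H]2/C=C(/C)[C@@H](OC(C)=O)C/C=C(/C)[C@H](OC(=O)O3)[C@@H]3[C@@H]12 | intermediate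
24 | (E)-2-methylbut-2-en-1-ol | C/C=C(\C)CO | starting material
25 | [(2S,3S)-2,3-dimethyloxiran-2-yl]methanol | OC[C@]1(C)O[C@H]1C | intermediate
26 | (2R,3S)-2,3-dimethyloxirane-2-carbaldehyde | O=C[C@]1(C)O[C@H]1C | intermediate
27 | (2R,3S)-2,3-dimethyloxirane-2-carboxylic acid | OC(=O)[C@]1(C)O[C@H]1C | intermediate
28 | (1(10)Z,4Z)-3β-acetoxy-8β-hydroxy-9α-[(2R,3S)-2,3-dimethyloxirane-2-carbonyloxy]germacra-1(10),4,11(13)-trien-12,6β-olide, (3S,6S,7R,8S,9S) | C=C1C(=O)O[C@H]2/C=C(/C)[C@@H](OC(C)=O)C/C=C(/C)[C@H](OC(=O)[C@]3(C)O[C@H]3C)[C@@H](O)[C@@H]12 | target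

**Step count**
Total: 17 steps. Longest linear sequence: 12 steps (7 → 9 → 11 → 13 → 15 → 16 → 18 → 19 → 20 → 21 → 22 → 23 → 28).

**Steps most likely to fail**

Step 9 (allylation/lactonisation). The cis relation follows from the Z allyl geometry, but the facial sense relative to C8 rests on an A(1,3)-strain argument (alkoxy outside, alkyl anti) and could be low or reversed. Fallback, from 16 back to 18: palladium-catalysed borylation of 16 (B2pin2, Pd2(dba)3 cat., toluene) gives the Z 2-(methoxycarbonyl)allyl pinacolboronate F1. Allylboration of 4 catalysed by a chiral BINOL-derived phosphoric acid (TRIP, the enantiomer matched to the required face) then gives the pinacol borate of the syn adduct F2 through a closed transition state under catalyst control. Acid (TsOH cat., CH2Cl2) lactonises F2 to 18.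

Step 11 (Ni/Cr macrocyclisation). The yield of a strained ten-membered ring is uncertain and the C3 configuration is substrate-controlled and not predictable. Fallback, from 19 back to 20: if the cyclisation gives mainly the 3α-alcohol F3, the crude alcohol mixture is oxidised with Dess–Martin periodinane to the macrocyclic Z-enone F4. Reduction with (R)-2-methyl-CBS-oxazaborolidine and catecholborane at −78 °C (Corey–Bakshi–Shibata, reagent control, alkenyl as the large group) then gives the 3β (3S) alcohol 20.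

Step 17 (the proposed palladium/borane acyloxylation). It can fail through ionisation of the C3 acetate or the C6 lactone oxygen, attack at the distal terminus C1, loss of Z geometry by allyl isomerisation, or attack of the 8-alkoxide on the lactone. Fallback by known chemistry, from 22 back to 28: acid 27 is converted with 2,4,6-trichlorobenzoyl chloride and Et3N into the mixed anhydride F5. F5 is added to diol 22 with DMAP in toluene at −20 °C (Yamaguchi esterification). The allylic 9-OH is judged the less hindered and more acidic hydroxyl and should acylate first to give 28, though this selectivity is unproven. The 8-O-acyl regioisomer F6 is removed by chromatography.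

Further compounds
F1 | step 9 | methyl (E)-3-[(4S,5S)-5-((Z)-5,5-dimethoxypent-2-en-2-yl)-2,2-dimethyl-1,3-dioxolan-4-yl]-2-[(4,4,5,5-tetramethyl-1,3,2-dioxaborolan-2-yl)methyl]prop-2-enoate | COC(OC)C/C=C(/C)[C@H](OC(C)(C)O1)[C@@H]1/C=C(\CB2OC(C)(C)C(C)(C)O2)C(=O)OC
F2 | step 9 | pinacol borate ester of hydroxy ester 17 | COC(=O)C(=C)[C@@H]([C@@H](OB2OC(C)(C)C(C)(C)O2)/C=C(/C)I)[C@@H]1OC(C)(C)O[C@H]1/C(C)=C\CC(OC)OC
F3 | step 11 | (1(10)Z,4Z)-3α-hydroxy-8β,9α-(isopropylidenedioxy)germacra-1(10),4,11(13)-trien-12,6β-olide (3-epimer of 20) | C=C1C(=O)O[C@H]2/C=C(/C)[C@H](O)C/C=C(/C)[C@H](OC(C)(C)O3)[C@@H]3[C@@H]12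
F4 | step 11 | (1(10)Z,4Z)-8β,9α-(isopropylidenedioxy)-3-oxogermacra-1(10),4,11(13)-trien-12,6β-olide | C=C1C(=O)O[C@H]2/C=C(/C)C(=O)C/C=C(/C)[C@H](OC(C)(C)O3)[C@@H]3[C@@H]12
F5 | step 17 | (2R,3S)-2,3-dimethyloxirane-2-carboxylic 2,4,6-trichlorobenzoic anhydride | O=C(OC(=O)[C@]1(C)O[C@H]1C)c1c(Cl)cc(Cl)cc1Cl
F6 | step 17 | (1(10)Z,4Z)-3β-acetoxy-9α-hydroxy-8β-[(2R,3S)-2,3-dimethyloxirane-2-carbonyloxy]germacra-1(10),4,11(13)-trien-12,6β-olide | C=C1C(=O)O[C@H]2/C=C(/C)[C@@H](OC(C)=O)C/C=C(/C)[C@H](O)[C@@H](OC(=O)[C@]3(C)O[C@H]3C)[C@@H]12
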